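**Remarks on the chemistry (assumptions, one line each)**

- Ring atoms are numbered as in drimane: C1–C10 in the decalin, C11 = the CH2O carbon on C9, C12 = the exocyclic methylene carbon on C8; in this numbering the target is 3R (axial 3α-OH), 5R (5α-H), 9S (9α-H), 10S (10β-CH3).
- In the acyclic compounds the chain locants map as chain C1 = C11, C2 = C9, C3 = C10, C4 = C1, C5 = C2, C6 = C3, C7 = C4, C8 = C5, C9 = C6, C10 = C7, C11 = C8, C12 = C12.
- Methyl geranate is assumed to be used as the pure (2E)-isomer.
- (+)-Ipc2BH means the diisopinocampheylborane prepared from (−)-α-pinene and BH3·SMe2; this series is assumed to add to the Re face of an aliphatic aldehyde.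

## Analysis of the target

The target is the umbelliferone (7-hydroxycoumarin) ether of a drimane-type sesquiterpene: a trans-fused decalin made of ring A (C1–C5, C10) and ring B (C5–C10), with a gem-dimethyl group on C4, an angular methyl on C10, a secondary alcohol on C3, an exocyclic methylene (C12) on C8 and the CH2–O–aryl arm (C11) on C9. Ring B contains a conjugated diene built from the ring alkene C6=C7 and the exocyclic alkene C8=C12, locked s-trans; this unit is exactly what a vinylallene leaves behind after it has served as the diene of a [4+2] cycloaddition, and the route is built on that feature. There are four stereocentres, C3 (R), C5 (R), C9 (S) and C10 (S): H5 is trans to the C10 methyl, the C11 arm is cis to the C10 methyl (equatorial), and the C3 hydroxyl is axial, on the face opposite to the C10 methyl. C5, C9 and C10 are contiguous and form one problem of relative configuration, whereas C3 lies beyond the quaternary C4 and is best set by a reagent at the ketone stage. The fusion bond C5–C10 joins a quaternary carbon to a carbon that sits next to the second quaternary carbon C4, and is the most hindered bond of the skeleton. The sensitive groups are the exocyclic diene (acid moves the double bonds into the ring), H9 (allylic to the diene and β to the aryloxy group, so base can epimerise C9 or expel the phenol) and the coumarin lactone (hydride, organometallics, hydroxide). The synthesis is hard because ring B is functionalised at four contiguous carbons (C6–C9) without a heteroatom at C6 or C7, so C6=C7 cannot easily be introduced late into a saturated drimane, and because the axial C3 alcohol is the epimer that a chair–chair epoxy-polyene cyclisation does not give together with this ring fusion.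

## Retrosynthetic reasoning

**C11–O ether (15 ⇒ 13 + 14).** The aryl ether is cut first, so that the coumarin 14 enters in the last step and never meets hydride reagents. The forward reaction must etherify the primary C11 alcohol of diol 13 in the presence of the hindered axial C3 alcohol, without base strong enough to touch H9.

**C3 and C11 oxidation levels (13 ⇒ 11 ⇒ 10).** Diol 13 is traced back to keto ester 11, and 11 to the hydroxy ester 10. The axial C3 alcohol is then a reagent-controlled result: a bulky hydride attacks the 4,4-dimethyl-3-ketone along the equatorial direction. This frees the C3 carbinol of 10 to serve, with the opposite configuration, as a stereochemical relay in the key step. The ester at C9 is the dienophile's activating group and becomes C11.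

**Key disconnection, C5–C10 and C8–C9 (10 ⇒ 9).** The C6=C7/C8=C12 diene of ring B is the retron of a Diels–Alder reaction in which a vinylallene (C5=C6–C7=C8=C12) is the diene and C9=C10 the dienophile. Because C5 and C10 are both atoms of ring A, the retro-cycloaddition opens both rings at once and leaves the acyclic tetraene ester 9, in which C1–C4 is the tether. No other cut of ring B gives the C6=C7 alkene directly. What is gained: both rings, the quaternary C10, three stereocentres (C5, C9, C10) and the complete diene from a chain with one stereocentre and no ring. The forward reaction has to form the most hindered bond of the target intramolecularly, with endo selectivity (trans fusion) and with facial control from C3.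

**C7–C8 (9 ⇒ 8).** The vinylallene is cut between the alkene and the allene. The forward step is a palladium-catalysed coupling of the (E)-alkenyl iodide 8 with a commercial three-carbon allenyl-metal reagent; it must be mild enough that 9 can be isolated.

**C5=C6 and C5 (8 ⇒ 7 ⇒ 5).** The alkenyl iodide comes from the α-quaternary aldehyde 7 by one-carbon iodo-olefination, and 7 from the terminal vinyl group of 5 by ozonolysis. The forward cleavage has to spare the conjugated ester alkene.

**C3–C4 (5 ⇒ 3).** The bond between the carbinol carbon and the quaternary carbon is cut. The forward reaction is an asymmetric tert-prenylation of aldehyde 3, which sets C3 and builds the gem-dimethyl carbon C4 with its vinyl handle in one step.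

**Origin of the dienophile (3 ⇒ 1).** Aldehyde 3 is methyl geranate 1 without its isopropylidene end. Compound 1 already contains C11, the (E)-C9=C10 alkene with the C10 methyl, and C1–C3, so the dienophile geometry is bought, not made.

## Alternatives that were turned down

**Alternative 1:** (the textbook disconnection) C5–C10 and C8–C9 are cut as above, but in the biomimetic sense: cyclisation of the (10S)-10,11-epoxyfarnesyl acetate A1. The forward key step is a radical cyclisation of A1 with Cp2TiCl (trivalent titanium: epoxide opening, two 6-endo closures, loss of a β-hydrogen) to the bicyclic alcohol A2, which has the trans-decalin, C5/C9/C10 and the exocyclic C8=C12 alkene. It was turned down because A2 is one unsaturation short exactly where the target is hard. C6 and C7 are unactivated methylenes, so C6=C7 would need allylic oxidation at C7 and a regioselective 1,2-elimination towards C6 on an acid-sensitive diene, with the risk that C8=C12 moves into the ring. A2 also has the equatorial 3β-alcohol, so the same oxidation–reduction at C3 is needed, plus acetate cleavage and etherification. The sequence would be about four steps longer than the route below, and cyclisations of this type tend to stop partly at monocyclic products.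

**Alternative 2:** C1–C10 and C4–C5 are cut (Robinson annulation), so that ring A is annulated onto a ring-B dione. The forward key step is the proline-catalysed annulation to the Wieland–Miescher ketone A3, followed by deconjugative gem-dimethylation at C4 to the dione A4, which holds C10, the C4 methyls and the C3 carbonyl. It was turned down because the key step sets only C10. C5 would have to be set by reduction of the C5=C6 alkene, and every ring-B carbon from C6 to C9 still has to be worked on one at a time (C9 ketone to C9–CH2O, C8 methylene, C6=C7 alkene) next to a neopentyl centre. That is more than ten linear steps after the annulation, none of which builds the skeleton.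

**Alternative 3:** C9–C10 and C7–C8 are cut: an intermolecular Diels–Alder reaction of the ring-A vinylcyclohexene A5 (diene C10=C5–C6=C7) with the allenoate A6, in which the allene again supplies the exocyclic methylene. The forward key step is the thermal or Lewis acid promoted cycloaddition to A7. It was turned down because the new ring alkene lands at C5=C6, not at C6=C7. A7 has no stereocentre at C5, and moving a ring-fusion alkene outward while creating the trans H5 has no direct solution. In addition the quaternary C10 would be made intermolecularly at a fully substituted diene terminus, with only remote facial control from C3 and no control of endo/exo at C9.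

Key step: step 6

## Route

Step 1
Reactants: 1 methyl (2E)-3,7-dimethylocta-2,6-dienoate (methyl geranate)
Product: 3 methyl (2E)-3-methyl-6-oxohex-2-enoate, via ozonide 2 (not isolated)
Conditions: O3, CH2Cl2, −78 °C (Sudan Red 7B end-point); PPh3, −78 °C → rt
Reagents that add atoms: ozone, O=[O+][O-]
Why: Ozone is electrophilic and should attack the electron-rich trisubstituted C6=C7 alkene far faster than the ester-conjugated C2=C3 alkene; reductive work-up of the ozonide gives the aldehyde (alkene ozonolysis) and leaves the (E)-enoate, the future dienophile, untouched.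

Step 2
Reactants: 3 methyl (2E)-3-methyl-6-oxohex-2-enoate
Product: 5 methyl (2E,6S)-6-hydroxy-3,7,7-trimethylnona-2,8-dienoate, via diisopinocampheylborinate 4 (not isolated)
Conditions: (+)-Ipc2BH, 3-methylbuta-1,2-diene, THF, −25 °C; then 3, −78 °C; NaBO3·4H2O, THF/H2O, rt
Reagents that add atoms: 3-methylbuta-1,2-diene, CC(C)=C=C
Why: Hydroboration of the allene gives the prenylborane, which adds to the aldehyde with allylic transposition through a closed chair (Zimmerman–Traxler) transition state (Brown asymmetric prenylboration), so the C3 carbinol and the quaternary C4 are made together. The Ipc groups from (−)-α-pinene should direct the attack to the Re face, which corresponds to the (6S)-carbinol; the antipodal borane would give the (6R)-carbinol. The mild perborate work-up spares the methyl ester and the enoate.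

Step 3
Reactants: 5 methyl (2E,6S)-6-hydroxy-3,7,7-trimethylnona-2,8-dienoate
Product: 7 methyl (2E,6S)-6-hydroxy-3,7,7-trimethyl-8-oxooct-2-enoate, via ozonide 6 (not isolated)
Conditions: O3 (1.0 equiv), CH2Cl2, −78 °C (Sudan Red 7B end-point); PPh3, −78 °C → rt; used crude
Reagents that add atoms: ozone, O=[O+][O-]
Why: Alkene ozonolysis; the isolated vinyl group should react before the conjugated, electron-poor enoate alkene, and the dye end-point limits the ozone dose. The β-hydroxy aldehyde has no α-hydrogen, so it cannot dehydrate or epimerise, and it is carried on without purification.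

Step 4
Reactants: 7 methyl (2E,6S)-6-hydroxy-3,7,7-trimethyl-8-oxooct-2-enoate
Product: 8 methyl (2E,6S,8E)-6-hydroxy-9-iodo-3,7,7-trimethylnona-2,8-dienoate
Conditions: CrCl2, CHI3, THF/1,4-dioxane, 0 °C → rt
Reagents that add atoms: iodoform, IC(I)I
Why: Takai iodo-olefination: the geminal dichromium species formed from iodoform and divalent chromium adds to the aldehyde and eliminates to the (E)-alkenyl iodide, with E-selectivity that should be high for an α-quaternary aldehyde. The chromium reagent tolerates the free hydroxyl and the enoate.

Step 5
Reactants: 8 methyl (2E,6S,8E)-6-hydroxy-9-iodo-3,7,7-trimethylnona-2,8-dienoate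
Product: 9 methyl (2E,6S,8E)-6-hydroxy-3,7,7-trimethyldodeca-2,8,10,11-tetraenoate
Conditions: tributyl(propa-1,2-dien-1-yl)stannane, Pd2(dba)3 (cat.), AsPh3, NMP, rt, dark
Reagents that add atoms: tributyl(propa-1,2-dien-1-yl)stannane, C=C=C[Sn](CCCC)(CCCC)CCCC
Why: Stille coupling: oxidative addition of zerovalent palladium to the alkenyl iodide with retention of the (E)-geometry, then transfer of the allenyl group from tin at its tin-bearing carbon, gives the vinylallene. The weakly bound AsPh3 ligand lets the coupling run at room temperature, so 9 should be isolable before it cyclises.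

Step 6
Reactants: 9 methyl (2E,6S,8E)-6-hydroxy-3,7,7-trimethyldodeca-2,8,10,11-tetraenoate
Product: 10 methyl (1S,4aR,6S,8aS)-6-hydroxy-5,5,8a-trimethyl-2-methylidene-1,2,4a,5,6,7,8,8a-octahydronaphthalene-1-carboxylate
Conditions: PhMe (0.01 M), BHT (cat.), 100 °C, sealed tube, argon
Reagents that add atoms: none
Why: Concerted but asynchronous thermal [4+2] cycloaddition: the vinylallene of 9 reacts through C5=C6 and C7=C8 with the tethered (E)-enoate C9=C10, so that C5–C10 and C8–C9 are formed, the new ring alkene appears at C6=C7 and the untouched distal allene bond C8=C12 becomes the exocyclic methylene. The closest known reaction type is the intramolecular Diels–Alder reaction of vinylallenes, which are unusually reactive dienes because the sp carbon C8 carries no inward substituent and cumulene strain is released. Ring B is closed by the cycloaddition itself and ring A by the four-carbon tether C1–C4 (type-one intramolecular Diels–Alder reaction of a 1,7,9-decatriene through a chair-like tether, assisted by the gem-dimethyl group on C4). The cis relationship between the C10 methyl and the C9 ester is fixed by suprafacial addition to the (E)-enoate. The trans ring fusion follows from the transition state with the ester endo and the tether exo, which is favoured by secondary orbital overlap, by the absence of a clash between an exo ester and the C12 hydrogen that points towards the dienophile, and because both chair-like cis-fused arrangements keep a syn-axial contact with the axial C4 methyl that is at least as large as the CH3/CH3 contact of the trans mode. The absolute sense is relayed from C3 (the 6S centre of 9): with the hydroxyl equatorial in the chair-like tether, the diene is attacked on the face that gives 5R, 9S and 10S. The selectivities needed are endo over exo and equatorial over axial carbinol; the second is expected to be the weaker one, and the minor trans-fused diastereomer (axial hydroxyl, enantiomeric decalin) is removed by chromatography at this stage, before C3 is oxidised. A [1,5]-hydrogen shift of the vinylallene is impossible because C4 is quaternary, and the product diene is locked s-trans, so it cannot react on as a diene.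

Step 7
Reactants: 10 methyl (1S,4aR,6S,8aS)-6-hydroxy-5,5,8a-trimethyl-2-methylidene-1,2,4a,5,6,7,8,8a-octahydronaphthalene-1-carboxylate
Product: 11 methyl (1S,4aR,8aS)-5,5,8a-trimethyl-2-methylidene-6-oxo-1,2,4a,5,6,7,8,8a-octahydronaphthalene-1-carboxylate
Conditions: Dess–Martin periodinane, NaHCO3, CH2Cl2, 0 °C → rt
Reagents that add atoms: none
Why: Dess–Martin oxidation of the hindered secondary alcohol under buffered, near-neutral conditions, so that neither the acid-labile exocyclic diene nor the β,γ-unsaturated ester (H9) should isomerise. The relay stereocentre C3 is erased after it has done its work.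

Step 8
Reactants: 11 methyl (1S,4aR,8aS)-5,5,8a-trimethyl-2-methylidene-6-oxo-1,2,4a,5,6,7,8,8a-octahydronaphthalene-1-carboxylate
Product: 13 (2R,4aS,5S,8aR)-5-(hydroxymethyl)-1,1,4a-trimethyl-6-methylidene-1,2,3,4,4a,5,6,8a-octahydronaphthalen-2-ol, via 3α-hydroxy ester 12 (not isolated)
Conditions: LiBH(s-Bu)3, THF, −78 °C; then i-Bu2AlH, −78 → 0 °C; aq. Rochelle salt
Reagents that add atoms: none
Why: The bulky trialkylborohydride avoids the axial trajectory (syn-axial H1α and H5α) and delivers hydride to the equatorial 3β position, which gives the axial 3R alcohol, the usual outcome for 4,4-dimethyl-3-keto terpenoids; the ester is not touched at −78 °C. i-Bu2AlH then reduces the hindered ester to the primary C11 alcohol in the same flask; neither hydride adds to the isolated, non-conjugated diene.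

Step 9
Reactants: 13 (2R,4aS,5S,8aR)-5-(hydroxymethyl)-1,1,4a-trimethyl-6-methylidene-1,2,3,4,4a,5,6,8a-octahydronaphthalen-2-ol; 14 7-hydroxy-2H-chromen-2-one (umbelliferone)
Product: 15 7-{[(1S,4aR,6R,8aS)-6-hydroxy-5,5,8a-trimethyl-2-methylidene-1,2,4a,5,6,7,8,8a-octahydronaphthalen-1-yl]methoxy}-2H-chromen-2-one
Conditions: PPh3, DIAD, THF, 0 °C → rt
Reagents that add atoms: none
Why: Mitsunobu etherification: the acidic phenol 14 displaces the oxyphosphonium of the primary C11 alcohol by SN2 at CH2, so no stereocentre is touched. The axial, neopentyl-type C3 alcohol should be too hindered to be activated, and the neutral conditions spare the coumarin lactone and the diene.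

## Compound list

1 | methyl (2E)-3,7-dimethylocta-2,6-dienoate (methyl geranate) | COC(=O)/C=C(\C)CCC=C(C)C | starting material
2 | methyl (2E)-5-(5,5-dimethyl-1,2,4-trioxolan-3-yl)-3-methylpent-2-enoate (ozonide, mixture of epimers) | COC(=O)/C=C(\C)CCC1OOC(C)(C)O1 | intermediate
3 | methyl (2E)-3-methyl-6-oxohex-2-enoate | COC(=O)/C=C(\C)CCC=O | intermediate
4 | methyl (2E,6S)-6-[(diisopinocampheylboranyl)oxy]-3,7,7-trimethylnona-2,8-dienoate (Ipc groups from (−)-α-pinene) | COC(=O)/C=C(\C)CC[C@H](OB([C@H]1C[C@H]2C[C@@H]([C@@H]1C)C2(C)C)[C@H]1C[C@H]2C[C@@H]([C@@H]1C)C2(C)C)C(C)(C)C=C | intermediate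
5 | methyl (2E,6S)-6-hydroxy-3,7,7-trimethylnona-2,8-dienoate | COC(=O)/C=C(\C)CC[C@H](O)C(C)(C)C=C | intermediate
6 | methyl (2E,6S)-6-hydroxy-3,7-dimethyl-7-(1,2,4-trioxolan-3-yl)oct-2-enoate (ozonide, mixture of epimers) | COC(=O)/C=C(\C)CC[C@H](O)C(C)(C)C1OOCO1 | intermediate
7 | methyl (2E,6S)-6-hydroxy-3,7,7-trimethyl-8-oxooct-2-enoate | COC(=O)/C=C(\C)CC[C@H](O)C(C)(C)C=O | intermediate
8 | methyl (2E,6S,8E)-6-hydroxy-9-iodo-3,7,7-trimethylnona-2,8-dienoate | COC(=O)/C=C(\C)CC[C@H](O)C(C)(C)/C=C/I | intermediate
9 | methyl (2E,6S,8E)-6-hydroxy-3,7,7-trimethyldodeca-2,8,10,11-tetraenoate | COC(=O)/C=C(\C)CC[C@H](O)C(C)(C)/C=C/C=C=C | intermediate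
10 | methyl (1S,4aR,6S,8aS)-6-hydroxy-5,5,8a-trimethyl-2-methylidene-1,2,4a,5,6,7,8,8a-octahydronaphthalene-1-carboxylate | C=C1C=C[C@H]2C(C)(C)[C@@H](O)CC[C@]2(C)[C@H]1C(=O)OC | intermediate
11 | methyl (1S,4aR,8aS)-5,5,8a-trimethyl-2-methylidene-6-oxo-1,2,4a,5,6,7,8,8a-octahydronaphthalene-1-carboxylate | C=C1C=C[C@H]2C(C)(C)C(=O)CC[C@]2(C)[C@H]1C(=O)OC | intermediate
12 | methyl (1S,4aR,6R,8aS)-6-hydroxy-5,5,8a-trimethyl-2-methylidene-1,2,4a,5,6,7,8,8a-octahydronaphthalene-1-carboxylate | C=C1C=C[C@H]2C(C)(C)[C@H](O)CC[C@]2(C)[C@H]1C(=O)OC | intermediate
13 | (2R,4aS,5S,8aR)-5-(hydroxymethyl)-1,1,4a-trimethyl-6-methylidene-1,2,3,4,4a,5,6,8a-octahydronaphthalen-2-ol | C=C1C=C[C@H]2C(C)(C)[C@H](O)CC[C@]2(C)[C@H]1CO | intermediate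
14 | 7-hydroxy-2H-chromen-2-one (umbelliferone) | O=c1ccc2ccc(O)cc2o1 | starting material
15 | 7-{[(1S,4aR,6R,8aS)-6-hydroxy-5,5,8a-trimethyl-2-methylidene-1,2,4a,5,6,7,8,8a-octahydronaphthalen-1-yl]methoxy}-2H-chromen-2-one | C=C1C=C[C@H]2C(C)(C)[C@H](O)CC[C@]2(C)[C@H]1COc1ccc2ccc(=O)oc2c1 | target

## Step count and least certain steps

Total step count: 9. Longest linear sequence: 9 steps (1 → 15); umbelliferone 14 enters in the last step.

**Step 6 (key step).** Three things may go wrong.
- Facial discrimination by the C3 carbinol may be weak: the equatorial preference of a hydroxyl next to a gem-dimethyl carbon is small, so both trans-fused diastereomers may form in comparable amounts.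
- The exo (cis-fused) mode may compete at 100 °C.
- Bond formation at the congested C5–C10 bond may be slow, so that oligomerisation of the allene competes.

Fallback (from 9, back at 13): the dienophile is changed from a thermally reacting ester to a Lewis acid bound enal that reacts some 180 °C lower, which should sharpen both endo and facial selectivity. Ester 9 is reduced with i-Bu2AlH (CH2Cl2, −78 °C) to (2E,6S,8E)-3,7,7-trimethyldodeca-2,8,10,11-tetraene-1,6-diol F1. The allylic alcohol alone is oxidised with MnO2 (CH2Cl2, rt) to (2E,6S,8E)-6-hydroxy-3,7,7-trimethyldodeca-2,8,10,11-tetraenal F2. Treatment with Me2AlCl (2.2 equiv, CH2Cl2, −78 → −40 °C; the carbinol is carried as its chloro(methyl)aluminium alkoxide) should give the Lewis acid promoted intramolecular Diels–Alder adduct (1S,4aR,6S,8aS)-6-hydroxy-5,5,8a-trimethyl-2-methylidene-1,2,4a,5,6,7,8,8a-octahydronaphthalene-1-carbaldehyde F3. Buffered Dess–Martin oxidation then gives (1S,4aR,8aS)-5,5,8a-trimethyl-2-methylidene-6-oxo-1,2,4a,5,6,7,8,8a-octahydronaphthalene-1-carbaldehyde F4, and LiBH(s-Bu)3 (2.5 equiv, THF, −78 °C) reduces both carbonyl groups to give diol 13. F3 and F4 are β,γ-unsaturated aldehydes and would be carried on without storage.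

**Step 3 (with step 4).** Ozone may also attack the trisubstituted enoate alkene before the vinyl group is consumed, and the free β-hydroxy aldehyde 7 may undergo retro-aldol cleavage or oligomerise under the chromium conditions of step 4.

Fallback (from 3, back at 8): C5 is brought in as an alkyne, so that no oxidative cleavage and no β-hydroxy aldehyde are needed. Aldehyde 3 is propargylated with 4,4,5,5-tetramethyl-2-(3-methylbuta-1,2-dien-1-yl)-1,3,2-dioxaborolane (toluene, 60 °C; closed SE2′ transition state) to racemic methyl (2E)-6-hydroxy-3,7,7-trimethylnon-2-en-8-ynoate F5. Dess–Martin oxidation gives methyl (2E)-3,7,7-trimethyl-6-oxonon-2-en-8-ynoate F6. Corey–Bakshi–Shibata reduction ((R)-2-methyl-CBS-oxazaborolidine, catecholborane, toluene, −78 °C; tert-alkyl against primary alkyl) should give methyl (2E,6S)-6-hydroxy-3,7,7-trimethylnon-2-en-8-ynoate F7. Hydrozirconation with Cp2Zr(H)Cl (2.2 equiv, THF, rt) and iodinolysis (I2, 0 °C) then give the (E)-alkenyl iodide 8.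

**Step 5.** The tin reagent may transfer its three carbons in the propargyl sense, giving a skipped enyne, and the palladium catalyst may oligomerise the vinylallene. Premature cyclisation to 10 would be harmless.

Fallback (from 8, back at 9): the allene is made by reductive transposition, not by cross-coupling of an allenyl metal. Sonogashira coupling of 8 with prop-2-yn-1-ol (PdCl2(PPh3)2, copper monoiodide CuI, Et3N, rt) gives methyl (2E,6S,8E)-6,12-dihydroxy-3,7,7-trimethyldodeca-2,8-dien-10-ynoate F8. The Myers allene synthesis (2-nitrobenzenesulfonyl hydrazide, PPh3, DEAD, THF, −15 °C → rt) acts on the primary propargylic alcohol only: Mitsunobu displacement, loss of sulfinic acid, and retro-ene loss of N2 from the propargylic diazene give 9.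

**Step 9.** The activated C11 oxyphosphonium may eliminate across C9–C11 in preference to substitution, because H9 is allylic to the diene and the carbon is β-branched; this would give a cross-conjugated triene.

Fallback (from 13, back at 15): the polarity is reversed, so that C11–O is never a leaving group. Diol 13 is used as the nucleophile in a palladium-catalysed C–O coupling of Buchwald–Hartwig type with commercial 7-bromo-2H-chromen-2-one ([Pd(allyl)Cl]2, RockPhos, Cs2CO3, toluene, 80 °C). The primary alcohol should couple in preference to the hindered secondary one and give 15 directly. This fallback makes no new intermediate (entry F0).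

## Further compounds

F1 | step 6 | (2E,6S,8E)-3,7,7-trimethyldodeca-2,8,10,11-tetraene-1,6-diol | OC/C=C(\C)CC[C@H](O)C(C)(C)/C=C/C=C=C
F2 | step 6 | (2E,6S,8E)-6-hydroxy-3,7,7-trimethyldodeca-2,8,10,11-tetraenal | O=C/C=C(\C)CC[C@H](O)C(C)(C)/C=C/C=C=C
F3 | step 6 | (1S,4aR,6S,8aS)-6-hydroxy-5,5,8a-trimethyl-2-methylidene-1,2,4a,5,6,7,8,8a-octahydronaphthalene-1-carbaldehyde | C=C1C=C[C@H]2C(C)(C)[C@@H](O)CC[C@]2(C)[C@H]1C=O
F4 | step 6 | (1S,4aR,8aS)-5,5,8a-trimethyl-2-methylidene-6-oxo-1,2,4a,5,6,7,8,8a-octahydronaphthalene-1-carbaldehyde | C=C1C=C[C@H]2C(C)(C)C(=O)CC[C@]2(C)[C@H]1C=O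
F5 | step 3 | methyl (2E)-6-hydroxy-3,7,7-trimethylnon-2-en-8-ynoate (racemic) | COC(=O)/C=C(\C)CCC(O)C(C)(C)C#C
F6 | step 3 | methyl (2E)-3,7,7-trimethyl-6-oxonon-2-en-8-ynoate | COC(=O)/C=C(\C)CCC(=O)C(C)(C)C#C
F7 | step 3 | methyl (2E,6S)-6-hydroxy-3,7,7-trimethylnon-2-en-8-ynoate | COC(=O)/C=C(\C)CC[C@H](O)C(C)(C)C#C
F8 | step 5 | methyl (2E,6S,8E)-6,12-dihydroxy-3,7,7-trimethyldodeca-2,8-dien-10-ynoate | COC(=O)/C=C(\C)CC[C@H](O)C(C)(C)/C=C/C#CCO
F0 | step 9 | none | none
A1 | alternative 1 | [(2E,6E)-9-[(2S)-3,3-dimethyloxiran-2-yl]-3,7-dimethylnona-2,6-dien-1-yl] acetate | CC(=O)OC/C=C(\C)CC/C=C(\C)CC[C@@H]1OC1(C)C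
A2 | alternative 1 | [(1S,4aR,6S,8aS)-6-hydroxy-5,5,8a-trimethyl-2-methylidenedecahydronaphthalen-1-yl]methyl acetate | C=C1CC[C@H]2C(C)(C)[C@@H](O)CC[C@]2(C)[C@H]1COC(C)=O
A3 | alternative 2 | (8aS)-8a-methyl-3,4,8,8a-tetrahydronaphthalene-1,6(2H,7H)-dione (Wieland–Miescher ketone) | C[C@]12CCC(=O)C=C1CCCC2=O
A4 | alternative 2 | (8aS)-5,5,8a-trimethyl-3,7,8,8a-tetrahydronaphthalene-1,6(2H,5H)-dione | CC1(C)C(=O)CC[C@]2(C)C(=O)CCC=C12
A5 | alternative 3 | tert-butyldimethyl{[(1S)-2,2,4-trimethyl-3-vinylcyclohex-3-en-1-yl]oxy}silane | C=CC1=C(C)CC[C@H](O[Si](C)(C)C(C)(C)C)C1(C)C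
A6 | alternative 3 | methyl buta-2,3-dienoate | C=C=CC(=O)OC
A7 | alternative 3 | methyl (1S,6S,8aR)-6-[(tert-butyldimethylsilyl)oxy]-5,5,8a-trimethyl-2-methylidene-1,2,3,5,6,7,8,8a-octahydronaphthalene-1-carboxylate | C=C1CC=C2C(C)(C)[C@@H](O[Si](C)(C)C(C)(C)C)CC[C@]2(C)[C@H]1C(=O)OC
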